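## Retrosynthetic overview
1. The target is 8,3'-dihydroxy-6,7,4',5'-tetramethoxyflavone. Rings A and B are bought as benzenoid building blocks, and only the pyranone ring C is built, in the last step.
2. Ring C (O1–C2 bond) comes from acid cyclodehydration of a 1-(2-hydroxyaryl)-3-aryl-1,3-diketone. The only protecting group, a 3'-O-TBS ether, is lost in the same pot.
3. The diketone (C2–C3 bond) comes from C-acylation of the polylithiated, unprotected 2,3-dihydroxy-4,5-dimethoxyacetophenone with 3-TBSO-4,5-dimethoxybenzoyl chloride.
4. The A-ring ketone comes from Friedel–Crafts acetylation of symmetric 1,2,3,4-tetramethoxybenzene, followed by chelation-directed BCl3 removal of the 2- and 3-O-methyl groups.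
5. The B-ring acid chloride comes from bis-silylation of 3-hydroxy-4,5-dimethoxybenzoic acid, followed by neutral conversion of the silyl ester to the acid chloride.

Assumption: the target has no stereocentre and no stereogenic double bond, so it is achiral and "single enantiomer" needs no stereocontrol. Compounds 1 and 5 are taken as catalogue chemicals.

## Route

Step 1
Reactants: 1 1,2,3,4-tetramethoxybenzene
Product: 2 1-(2,3,4,5-tetramethoxyphenyl)ethanone
Conditions: AcCl (1.1 equiv), AlCl3 (1.2 equiv), CH2Cl2, 0 °C, 1 h; ice/1 M HCl
Reagents that add atoms: acetyl chloride CC(=O)Cl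
Why: In this Friedel–Crafts acylation the two free positions of symmetric 1 are equivalent and activated by ortho and para methoxy groups, so a single mono-ketone forms, the acyl group blocks a second acylation, and no stereocentre is created.

Step 2
Reactants: 2 1-(2,3,4,5-tetramethoxyphenyl)ethanone
Product: 4 1-(2,3-dihydroxy-4,5-dimethoxyphenyl)ethanone, via cyclic chloroborate 3 (not isolated)
Conditions: BCl3 (1 M in CH2Cl2, 1.1 + 1.1 equiv in two portions), CH2Cl2, 0 °C to rt, 16 h, Ar; ice/1 M HCl
Reagents that add atoms: none
Why: In this chelation-directed Lewis-acid ether cleavage, BCl3 bound to the ketone oxygen removes the ortho 2-O-methyl first and the resulting aryloxyboron chloride then takes the neighbouring 3-O-methyl by closing the five-membered catechol borate 3, which leaves the 4- and 5-OMe groups intact, as in the known conversion of 2,3,4-trimethoxybenzaldehyde to 2,3-dihydroxy-4-methoxybenzaldehyde.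

Step 3
Reactants: 5 3-hydroxy-4,5-dimethoxybenzoic acid
Product: 6 tert-butyldimethylsilyl 3-[(tert-butyldimethylsilyl)oxy]-4,5-dimethoxybenzoate
Conditions: TBSCl (2.4 equiv), imidazole (5 equiv), DMF, rt, 16 h; hexane extraction, quick cold-water wash
Reagents that add atoms: tert-butyldimethylsilyl chloride CC(C)(C)[Si](C)(C)Cl
Why: Imidazole-promoted silylation caps the phenol and the acid in one operation, and the silyl ester is kept on purpose as a latent acid chloride.

Step 4
Reactants: 6 tert-butyldimethylsilyl 3-[(tert-butyldimethylsilyl)oxy]-4,5-dimethoxybenzoate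
Product: 7 3-[(tert-butyldimethylsilyl)oxy]-4,5-dimethoxybenzoyl chloride
Conditions: (COCl)2 (1.2 equiv), DMF (cat.), CH2Cl2, 0 °C to rt until gas evolution stops; evaporate and use crude
Reagents that add atoms: oxalyl chloride O=C(Cl)C(=O)Cl
Why: Vilsmeier-type chlorination of a silyl ester gives the acid chloride and releases TBSCl instead of HCl, so the medium stays neutral and the aryl TBS ether survives.

Step 5
Reactants: 4 1-(2,3-dihydroxy-4,5-dimethoxyphenyl)ethanone; 7 3-[(tert-butyldimethylsilyl)oxy]-4,5-dimethoxybenzoyl chloride
Product: 9 1-(2,3-dihydroxy-4,5-dimethoxyphenyl)-3-{3-[(tert-butyldimethylsilyl)oxy]-4,5-dimethoxyphenyl}propane-1,3-dione, via trilithio trianion 8 (not isolated)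
Conditions: LiHMDS (1 M in THF, 4.2 equiv), THF, −78 °C to −10 °C, 2 h, Ar; recool to −78 °C, add 7 (1.0 equiv) in THF, then to rt, 4 h; ice/1 M HCl
Reagents that add atoms: none
Why: In this crossed Claisen-type C-acylation of a polylithiated hydroxyacetophenone the enolate carbon is far more nucleophilic than the two lithium phenoxides, the fourth equivalent of base stores the product as its enolate and so stops double acylation, and any 2-O-aroyl ester that forms converges on the same diketone by a Baker–Venkataraman O-to-C shift.

Step 6
Reactants: 9 1-(2,3-dihydroxy-4,5-dimethoxyphenyl)-3-{3-[(tert-butyldimethylsilyl)oxy]-4,5-dimethoxyphenyl}propane-1,3-dione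
Product: 11 8-hydroxy-2-(3-hydroxy-4,5-dimethoxyphenyl)-6,7-dimethoxy-4H-chromen-4-one, via 3'-O-TBS flavone 10 (not isolated)
Conditions: AcOH, H2SO4 (0.5 vol %), 95–100 °C, 1–3 h, N2; pour into water, filter, recrystallise (MeOH)
Reagents that add atoms: none
Why: In this acid-catalysed cyclodehydration (the closing stage of a Baker–Venkataraman flavone synthesis) only the 2-OH can reach the aroyl carbonyl through a six-membered ring, the hemiketal dehydrates to pyranone 10, the hot acid and the released water cleave the phenolic TBS ether, the methyl ethers are untouched, and no Wessely–Moser isomerisation is possible because there is no 5-OH.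

## Compound list
1 | 1,2,3,4-tetramethoxybenzene | COc1ccc(OC)c(OC)c1OC | starting material
2 | 1-(2,3,4,5-tetramethoxyphenyl)ethanone | CC(=O)c1cc(OC)c(OC)c(OC)c1OC | intermediate
3 | 1-(2-chloro-6,7-dimethoxy-1,3,2-benzodioxaborol-4-yl)ethanone (cyclic chloroborate, not isolated) | CC(=O)c1cc(OC)c(OC)c2OB(Cl)Oc12 | intermediate
4 | 1-(2,3-dihydroxy-4,5-dimethoxyphenyl)ethanone | CC(=O)c1cc(OC)c(OC)c(O)c1O | intermediate
5 | 3-hydroxy-4,5-dimethoxybenzoic acid | COc1cc(C(=O)O)cc(O)c1OC | starting material
6 | tert-butyldimethylsilyl 3-[(tert-butyldimethylsilyl)oxy]-4,5-dimethoxybenzoate | COc1cc(C(=O)O[Si](C)(C)C(C)(C)C)cc(O[Si](C)(C)C(C)(C)C)c1OC | intermediate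
7 | 3-[(tert-butyldimethylsilyl)oxy]-4,5-dimethoxybenzoyl chloride | COc1cc(C(=O)Cl)cc(O[Si](C)(C)C(C)(C)C)c1OC | intermediate
8 | trilithium enolate bis(phenoxide) of 4 (not isolated) | [Li+].[Li+].[Li+].C=C([O-])c1cc(OC)c(OC)c([O-])c1[O-] | intermediate
9 | 1-(2,3-dihydroxy-4,5-dimethoxyphenyl)-3-{3-[(tert-butyldimethylsilyl)oxy]-4,5-dimethoxyphenyl}propane-1,3-dione | COc1cc(C(=O)CC(=O)c2cc(OC)c(OC)c(O)c2O)cc(O[Si](C)(C)C(C)(C)C)c1OC | intermediate
10 | 2-{3-[(tert-butyldimethylsilyl)oxy]-4,5-dimethoxyphenyl}-8-hydroxy-6,7-dimethoxy-4H-chromen-4-one (not isolated) | COc1cc(-c2cc(=O)c3cc(OC)c(OC)c(O)c3o2)cc(O[Si](C)(C)C(C)(C)C)c1OC | intermediate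
11 | 8-hydroxy-2-(3-hydroxy-4,5-dimethoxyphenyl)-6,7-dimethoxy-4H-chromen-4-one (CNP0264497.0, achiral) | COc1cc(-c2cc(=O)c3cc(OC)c(OC)c(O)c3o2)cc(O)c1OC | target

## Step count and risks
Total step count: 6.
Longest linear sequence: 4 steps (1 → 2 → 4 → 9 → 11). The B-ring arm 5 → 6 → 7 → 9 → 11 is equally long.

**Step 2 is the most likely to fail.** The 4-OMe is flanked on both sides and is the next ether to be cleaved, so under- or over-demethylation can occur. The fallback sets out from 2 and comes back at 4. It replaces the second Lewis-acid cleavage with an oxidative demethylation whose position is fixed by the free phenol. Compound 2 is treated with only 1.0 equiv of BCl3 at −78 to 0 °C, which removes just the carbonyl-chelated methyl and gives 1-(2-hydroxy-3,4,5-trimethoxyphenyl)ethanone F1. IBX in THF/DMF at rt then transfers oxygen to the methoxy-bearing ortho carbon and expels methanol, giving 3-acetyl-5,6-dimethoxycyclohexa-3,5-diene-1,2-dione F2. This quinone is reduced in the same flask with aqueous Na2S2O4 to 4.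

**Step 5 is the second risk.** The trianion may be poorly soluble or air-sensitive, or it may be O-acylated at the 3-oxygen. The fallback sets out from 4 and comes back at 11, bypassing 7 to 10. It changes the bond-forming reaction from acylation to aldol condensation followed by oxidative cyclisation, with no protecting groups. Compound 4 and purchased 3-hydroxy-4,5-dimethoxybenzaldehyde F3 are condensed in HCl-saturated EtOH at rt. This acid-catalysed Claisen–Schmidt reaction tolerates free phenols and gives (E)-1-(2,3-dihydroxy-4,5-dimethoxyphenyl)-3-(3-hydroxy-4,5-dimethoxyphenyl)prop-2-en-1-one F4. Any flavanone formed alongside it converges in the next operation. Heating with I2 (10 mol %) in DMSO at 120 °C under N2 brings about oxa-Michael closure, α-iodination and HI elimination to give 11. This path is shorter on paper. It is kept as a fallback because the tetra-oxygenated catechol ring can be oxidised or iodinated under these conditions.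

**Step 1 is the third risk.** AlCl3 can strip the crowded inner methoxy groups of 1 or 2, and loss of the future 4-OMe cannot be repaired. The fallback sets out from 1 and comes back at 2. It replaces electrophilic substitution with directed ortho-metalation. Treatment of 1 with n-BuLi/TMEDA in THF at 0 °C gives (2,3,4,5-tetramethoxyphenyl)lithium F5. This is quenched at −78 °C with N-methoxy-N-methylacetamide and worked up with aqueous NH4Cl to give 2. No Lewis acid is present, so no ether can be cleaved.

## Further compounds
F1 | step 2 | 1-(2-hydroxy-3,4,5-trimethoxyphenyl)ethanone | CC(=O)c1cc(OC)c(OC)c(OC)c1O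
F2 | step 2 | 3-acetyl-5,6-dimethoxycyclohexa-3,5-diene-1,2-dione | CC(=O)C1=CC(OC)=C(OC)C(=O)C1=O
F3 | step 5 | 3-hydroxy-4,5-dimethoxybenzaldehyde (purchased) | COc1cc(C=O)cc(O)c1OC
F4 | step 5 | (E)-1-(2,3-dihydroxy-4,5-dimethoxyphenyl)-3-(3-hydroxy-4,5-dimethoxyphenyl)prop-2-en-1-one | COc1cc(/C=C/C(=O)c2cc(OC)c(OC)c(O)c2O)cc(O)c1OC
F5 | step 1 | (2,3,4,5-tetramethoxyphenyl)lithium | [Li]c1cc(OC)c(OC)c(OC)c1OC
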